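**Strategy.** Everything rests on cutting the C4'–C4a' bond of naphthalene ring D. The hindered C5–C8' biaryl is therefore made with a plain phenyl ring C, and ring D is grown afterwards. The feature exploited is the 3-methyl-1-naphthol pattern of ring D (C2'-Me, C4'-O), together with the single free carbon next to C8a', namely C4a', since C8' carries the isoquinoline. The precursor is a 5-aryl-tetrahydroisoquinoline (8-O-benzyl, N-CO2Me) whose ring C bears a 2-methyl-4-oxocyclobut-2-enyl group at C8a'. Heating opens the four-membered ring to an arylvinylketene that closes onto C4a', giving ring D and the C4' naphthol in one operation.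

Key step: step 13

Assumption: the SMILES fixes C1 and C3 (both R, methyl groups trans) but not the C5–C8' axis; the route sets no axial preference, so both atropo-diastereomers are expected from step 13 and are separated after step 16 (primed locants follow the alkaloid numbering, C8' at the biaryl bond).

Step 1
Reactants: 1 1-bromo-3,5-dimethoxybenzene; 2 tert-butyl (4R)-4-methyl-1,2,3-oxathiazolidine-3-carboxylate 2,2-dioxide
Product: 5 (2R)-1-(3,5-dimethoxyphenyl)propan-2-amine, via 3,5-dimethoxyphenylmagnesium bromide 3 (not isolated), via ring-opened N-Boc sulfamate salt 4 (not isolated)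
Conditions: 1, Mg, THF, reflux; 2, CuBr·SMe2 (10 mol%), THF, −30 °C to rt; then 3 M aq. HCl, MeOH, 50 °C; NaOH work-up
Reagents that add atoms: none
Why: Copper-catalysed SN2 opening of a cyclic sulfamidate by an aryl Grignard reagent occurs at the unhindered CH2–O carbon, so the C–N stereocentre (the later C3, R) is carried over untouched from the chiral pool, and acid then hydrolyses the N-sulfate and removes the Boc group.

Step 2
Reactants: 5 (2R)-1-(3,5-dimethoxyphenyl)propan-2-amine
Product: 6 N-[(2R)-1-(3,5-dimethoxyphenyl)propan-2-yl]acetamide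
Conditions: Ac2O, Et3N, CH2Cl2, 0 °C to rt
Reagents that add atoms: acetic anhydride CC(=O)OC(C)=O
Why: N-Acetylation of a primary amine brings in the two carbons that become C1 and its methyl group.

Step 3
Reactants: 6 N-[(2R)-1-(3,5-dimethoxyphenyl)propan-2-yl]acetamide
Product: 7 (3R)-6,8-dimethoxy-1,3-dimethyl-3,4-dihydroisoquinoline
Conditions: POCl3, MeCN, reflux
Reagents that add atoms: none
Why: Bischler–Napieralski cyclodehydration, in which the nitrilium ion attacks a ring carbon activated ortho/para by both methoxy groups; the two candidate carbons are equivalent by symmetry, so one dihydroisoquinoline should form with C3 untouched.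

Step 4
Reactants: 7 (3R)-6,8-dimethoxy-1,3-dimethyl-3,4-dihydroisoquinoline
Product: 9 (3R)-6-methoxy-1,3-dimethyl-3,4-dihydroisoquinolin-8-ol, via dichloroboron chelate 8 (not isolated)
Conditions: BCl3 (1.2 equiv), CH2Cl2, −78 °C to 0 °C; then aq. MeOH
Reagents that add atoms: none
Why: Chelation-directed Lewis-acid cleavage of an aryl methyl ether, as with ortho-methoxyaryl ketones: boron held on the imine nitrogen reaches only the peri C8 oxygen (six-membered chelate 8), chloride removes that methyl group, and the remote C6 ether is too unreactive towards BCl3 at this temperature.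

Step 5
Reactants: 9 (3R)-6-methoxy-1,3-dimethyl-3,4-dihydroisoquinolin-8-ol
Product: 10 (3R)-8-(benzyloxy)-6-methoxy-1,3-dimethyl-3,4-dihydroisoquinoline
Conditions: BnBr (1.05 equiv), K2CO3, DMF, rt
Reagents that add atoms: benzyl bromide BrCc1ccccc1
Why: Williamson ether synthesis, in which the phenoxide is far more nucleophilic than the imine nitrogen flanked by the C1 and C3 methyl groups, so O-benzylation should prevail.

Step 6
Reactants: 10 (3R)-8-(benzyloxy)-6-methoxy-1,3-dimethyl-3,4-dihydroisoquinoline
Product: 11 (1R,3R)-8-(benzyloxy)-6-methoxy-1,3-dimethyl-1,2,3,4-tetrahydroisoquinoline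
Conditions: AlMe3 (3 equiv), LiAlH4 (3 equiv), THF, −78 °C to 0 °C; aqueous work-up; chromatography to remove any cis isomer
Reagents that add atoms: none
Why: Lewis-acid-modified hydride reduction of a 1,3-dimethyl-3,4-dihydroisoquinoline: AlMe3 bound to nitrogen occupies the face opposite the C3 methyl group, so hydride should enter C1 on the face of that methyl group and set the C1 methyl trans (1R) under control of C3.

Step 7
Reactants: 11 (1R,3R)-8-(benzyloxy)-6-methoxy-1,3-dimethyl-1,2,3,4-tetrahydroisoquinoline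
Product: 12 methyl (1R,3R)-8-(benzyloxy)-6-methoxy-1,3-dimethyl-3,4-dihydro-1H-isoquinoline-2-carboxylate
Conditions: ClCO2Me, K2CO3, CH2Cl2/H2O, 0 °C to rt
Reagents that add atoms: methyl chloroformate COC(=O)Cl
Why: Schotten–Baumann acylation with a small chloroformate makes the hindered nitrogen neutral and non-nucleophilic for the metal and ketene chemistry ahead and stores the N-methyl carbon.

Step 8
Reactants: 12 methyl (1R,3R)-8-(benzyloxy)-6-methoxy-1,3-dimethyl-3,4-dihydro-1H-isoquinoline-2-carboxylate
Product: 13 methyl (1R,3R)-8-(benzyloxy)-5-iodo-6-methoxy-1,3-dimethyl-3,4-dihydro-1H-isoquinoline-2-carboxylate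
Conditions: NIS, TFA (10 mol%), MeCN, 0 °C to rt
Reagents that add atoms: N-iodosuccinimide O=C1CCC(=O)N1I
Why: Electrophilic aromatic iodination, in which C5 is para to the benzyloxy and ortho to the methoxy group whereas C7 is squeezed between two alkoxy groups, so the large electrophile should enter at C5.

Step 9
Reactants: 13 methyl (1R,3R)-8-(benzyloxy)-5-iodo-6-methoxy-1,3-dimethyl-3,4-dihydro-1H-isoquinoline-2-carboxylate; 14 2-bromo-1-iodo-4-methoxybenzene
Product: 17 methyl (1R,3R)-8-(benzyloxy)-5-(2-bromo-4-methoxyphenyl)-6-methoxy-1,3-dimethyl-3,4-dihydro-1H-isoquinoline-2-carboxylate, via (2-bromo-4-methoxyphenyl)magnesium chloride 15 (not isolated), via (2-bromo-4-methoxyphenyl)zinc chloride 16 (not isolated)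
Conditions: 14, iPrMgCl·LiCl, THF, −20 °C; ZnCl2, −20 °C to rt; then 13, Pd2(dba)3 (2.5 mol%), P(2-furyl)3 (10 mol%), THF, 50 °C
Reagents that add atoms: none
Why: Negishi coupling, in which halogen–magnesium exchange of 14 is selective for iodine, the zinc reagent 16 does not collapse to an aryne, and zerovalent palladium with a weakly donating phosphine inserts into the C–I bond of 13 much faster than into any C–Br bond, so bromine survives as the handle at C8a'.

Step 10
Reactants: 18 propyne; 19 trichloroacetyl chloride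
Product: 21 4,4-dichloro-3-methylcyclobut-2-en-1-one, via dichloroketene 20 (not isolated)
Conditions: Zn(Cu), 19 added slowly, excess condensed 18, Et2O/DME, 0 °C to rt, dry-ice condenser
Reagents that add atoms: none
Why: [2+2] cycloaddition of dichloroketene (made by zinc dechlorination of 19) with a terminal alkyne, in which the ketene carbonyl carbon bonds to the unsubstituted alkyne carbon and thereby places the methyl group at C3 next to CCl2.

Step 11
Reactants: 21 4,4-dichloro-3-methylcyclobut-2-en-1-one
Product: 22 4-chloro-3-methylcyclobut-2-en-1-one (racemic)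
Conditions: Zn dust (1.1 equiv), AcOH/Et2O, 0 °C
Reagents that add atoms: none
Why: Zinc/acetic acid reduction of an alpha,alpha-dichloro ketone can be held at the monochloride with a limited charge of zinc at low temperature, because the second C–Cl bond is reduced more slowly.

Step 12
Reactants: 17 methyl (1R,3R)-8-(benzyloxy)-5-(2-bromo-4-methoxyphenyl)-6-methoxy-1,3-dimethyl-3,4-dihydro-1H-isoquinoline-2-carboxylate; 22 4-chloro-3-methylcyclobut-2-en-1-one
Product: 25 methyl (1R,3R)-8-(benzyloxy)-6-methoxy-5-[4-methoxy-2-(2-methyl-4-oxocyclobut-2-en-1-yl)phenyl]-1,3-dimethyl-3,4-dihydro-1H-isoquinoline-2-carboxylate, via aryllithium 23 (not isolated), via arylzinc chloride 24 (not isolated)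
Conditions: 17, n-BuLi (1.05 equiv), THF, −78 °C, 15 min; ZnCl2, −78 °C to 0 °C; then 22 (1.5 equiv), Pd2(dba)3 (2.5 mol%), P(2-furyl)3 (10 mol%), THF, 0 °C to rt
Reagents that add atoms: none
Why: Negishi allyl–aryl coupling, the zinc version of the established palladium-catalysed coupling of 4-chlorocyclobutenones with aryl- and alkenylmetals: bromine–lithium exchange outruns attack on the carbamate at −78 °C, oxidative addition of 22 gives an oxocyclobutenyl palladium species whose two termini are equivalent (each a CH next to C=O) so only one regioisomer can form, and the base-free conditions at or below room temperature avoid both loss of HCl from 22 through its acidic methyl group and premature ring opening of 25.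

Step 13
Reactants: 25 methyl (1R,3R)-8-(benzyloxy)-6-methoxy-5-[4-methoxy-2-(2-methyl-4-oxocyclobut-2-en-1-yl)phenyl]-1,3-dimethyl-3,4-dihydro-1H-isoquinoline-2-carboxylate
Product: 28 methyl (1R,3R)-8-(benzyloxy)-5-(5-hydroxy-4-methoxy-7-methylnaphthalen-1-yl)-6-methoxy-1,3-dimethyl-3,4-dihydro-1H-isoquinoline-2-carboxylate, via (Z)-arylvinylketene 26 (not isolated), via cyclohexadienone tautomer 27 (not isolated)
Conditions: PhMe (0.01 M, dry, degassed), 110 °C, sealed vessel
Reagents that add atoms: none
Why: Release of ring strain drives a thermal conrotatory four-electron opening of the C4'–C1' bond of 25 to arylvinylketenes, and because this opening is reversible the ketene with ring C turned away from the C=C=O unit re-closes and the material drains through the (Z)-isomer 26, in which C4' lies next to C4a'. A disrotatory six-electron electrocyclization of 26 (C4'=C3', C2'=C1', C8a'=C4a') then forms the C4'–C4a' bond and the six-membered ring D as dienone 27, and the proton shift from C4a' to oxygen restores aromaticity and makes the sequence irreversible. The closest known reaction type is the thermolysis of 4-aryl- and 4-alkenylcyclobut-2-enones to 1-naphthols and phenols, the closing stage of the Danheiser benzannulation and a relative of the Moore cyclization. No stereocentre is created: the cyclobutenone carbon C1' becomes planar, so all diastereomers of 25 converge, C1 and C3 are remote and untouched, and the C5–C8' axis, which becomes configurationally stable only now, is not controlled. The step needs regioselective closure and a clean unimolecular course: the first is secured because C8', the other neighbour of C8a', carries the isoquinoline and because the four-membered ring fixes methyl at C2' and oxygen at C4', and the second is served by high dilution, exclusion of water and oxygen, and the absence of any O–H, N–H or basic nitrogen in 25.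

Step 14
Reactants: 28 methyl (1R,3R)-8-(benzyloxy)-5-(5-hydroxy-4-methoxy-7-methylnaphthalen-1-yl)-6-methoxy-1,3-dimethyl-3,4-dihydro-1H-isoquinoline-2-carboxylate
Product: 29 methyl (1R,3R)-8-(benzyloxy)-5-(4,5-dimethoxy-7-methylnaphthalen-1-yl)-6-methoxy-1,3-dimethyl-3,4-dihydro-1H-isoquinoline-2-carboxylate
Conditions: MeI, K2CO3, acetone, reflux
Reagents that add atoms: iodomethane CI
Why: Williamson methylation of the only free hydroxyl group, which the peri hydrogen bond to the C5' methoxy group slows but should not prevent in refluxing acetone.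

Step 15
Reactants: 29 methyl (1R,3R)-8-(benzyloxy)-5-(4,5-dimethoxy-7-methylnaphthalen-1-yl)-6-methoxy-1,3-dimethyl-3,4-dihydro-1H-isoquinoline-2-carboxylate
Product: 30 (1R,3R)-8-(benzyloxy)-5-(4,5-dimethoxy-7-methylnaphthalen-1-yl)-6-methoxy-1,2,3-trimethyl-1,2,3,4-tetrahydroisoquinoline
Conditions: LiAlH4, THF, reflux; aqueous work-up
Reagents that add atoms: none
Why: LiAlH4 reduction of a carbamate to an N-methyl amine (hydride addition, loss of methoxide, reduction of the formamide stage through an iminium ion) touches nothing else, since only ethers and arenes remain.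

Step 16
Reactants: 30 (1R,3R)-8-(benzyloxy)-5-(4,5-dimethoxy-7-methylnaphthalen-1-yl)-6-methoxy-1,2,3-trimethyl-1,2,3,4-tetrahydroisoquinoline
Product: 31 ancistrocongoline B, (1R,3R)-5-(4,5-dimethoxy-7-methylnaphthalen-1-yl)-6-methoxy-1,2,3-trimethyl-1,2,3,4-tetrahydroisoquinolin-8-ol
Conditions: H2 (1 atm), Pd/C, MeOH/EtOAc, rt; then preparative HPLC to separate the two atropo-diastereomers
Reagents that add atoms: none
Why: Catalytic hydrogenolysis of the benzyl aryl ether is much faster than reduction of the naphthalene or cleavage of the cyclic benzylic C1–N bond, so the C8 phenol is released with C1, C3 and the axis unchanged.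

**Compound list**

1 | 1-bromo-3,5-dimethoxybenzene | COc1cc(Br)cc(OC)c1 | starting material
2 | tert-butyl (4R)-4-methyl-1,2,3-oxathiazolidine-3-carboxylate 2,2-dioxide (commercial Boc sulfamidate of D-alaninol) | C[C@@H]1COS(=O)(=O)N1C(=O)OC(C)(C)C | starting material
3 | 3,5-dimethoxyphenylmagnesium bromide (not isolated) | COc1cc(OC)cc([Mg]Br)c1 | intermediate
4 | bromomagnesium N-(tert-butoxycarbonyl)-N-[(2R)-1-(3,5-dimethoxyphenyl)propan-2-yl]sulfamate (not isolated) | C[C@H](Cc1cc(OC)cc(OC)c1)N(C(=O)OC(C)(C)C)S(=O)(=O)[O-].[Mg+2].[Br-] | intermediate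
5 | (2R)-1-(3,5-dimethoxyphenyl)propan-2-amine | C[C@@H](N)Cc1cc(OC)cc(OC)c1 | intermediate
6 | N-[(2R)-1-(3,5-dimethoxyphenyl)propan-2-yl]acetamide | C[C@@H](NC(C)=O)Cc1cc(OC)cc(OC)c1 | intermediate
7 | (3R)-6,8-dimethoxy-1,3-dimethyl-3,4-dihydroisoquinoline | COc1cc(OC)c2c(c1)C[C@@H](C)N=C2C | intermediate
8 | B,B-dichloro N,O-boron chelate of (3R)-6-methoxy-1,3-dimethyl-3,4-dihydroisoquinolin-8-olate (not isolated) | COc1cc2c3c(c1)C[C@@H](C)[N+](=C3C)[B-](Cl)(Cl)O2 | intermediate
9 | (3R)-6-methoxy-1,3-dimethyl-3,4-dihydroisoquinolin-8-ol | COc1cc(O)c2c(c1)C[C@@H](C)N=C2C | intermediate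
10 | (3R)-8-(benzyloxy)-6-methoxy-1,3-dimethyl-3,4-dihydroisoquinoline | COc1cc(OCc2ccccc2)c2c(c1)C[C@@H](C)N=C2C | intermediate
11 | (1R,3R)-8-(benzyloxy)-6-methoxy-1,3-dimethyl-1,2,3,4-tetrahydroisoquinoline (trans) | COc1cc(OCc2ccccc2)c2c(c1)C[C@@H](C)N[C@@H]2C | intermediate
12 | methyl (1R,3R)-8-(benzyloxy)-6-methoxy-1,3-dimethyl-3,4-dihydro-1H-isoquinoline-2-carboxylate | COc1cc(OCc2ccccc2)c2c(c1)C[C@@H](C)N(C(=O)OC)[C@@H]2C | intermediate
13 | methyl (1R,3R)-8-(benzyloxy)-5-iodo-6-methoxy-1,3-dimethyl-3,4-dihydro-1H-isoquinoline-2-carboxylate | COc1cc(OCc2ccccc2)c2c(c1I)C[C@@H](C)N(C(=O)OC)[C@@H]2C | intermediate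
14 | 2-bromo-1-iodo-4-methoxybenzene (3-bromo-4-iodoanisole) | COc1ccc(I)c(Br)c1 | starting material
15 | (2-bromo-4-methoxyphenyl)magnesium chloride (not isolated) | COc1ccc([Mg]Cl)c(Br)c1 | intermediate
16 | (2-bromo-4-methoxyphenyl)zinc chloride (not isolated) | COc1ccc([Zn]Cl)c(Br)c1 | intermediate
17 | methyl (1R,3R)-8-(benzyloxy)-5-(2-bromo-4-methoxyphenyl)-6-methoxy-1,3-dimethyl-3,4-dihydro-1H-isoquinoline-2-carboxylate | COc1cc(OCc2ccccc2)c2c(c1-c1ccc(OC)cc1Br)C[C@@H](C)N(C(=O)OC)[C@@H]2C | intermediate
18 | propyne | CC#C | starting material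
19 | trichloroacetyl chloride | ClC(Cl)(Cl)C(Cl)=O | starting material
20 | dichloroketene (not isolated) | ClC(Cl)=C=O | intermediate
21 | 4,4-dichloro-3-methylcyclobut-2-en-1-one | CC1=CC(=O)C1(Cl)Cl | intermediate
22 | 4-chloro-3-methylcyclobut-2-en-1-one (racemic) | CC1=CC(=O)C1Cl | intermediate
23 | aryllithium from 17, Li in place of Br at C8a' (not isolated) | COc1cc(OCc2ccccc2)c2c(c1-c1ccc(OC)cc1[Li])C[C@@H](C)N(C(=O)OC)[C@@H]2C | intermediate
24 | arylzinc chloride from 17, ZnCl in place of Br at C8a' (not isolated) | COc1cc(OCc2ccccc2)c2c(c1-c1ccc(OC)cc1[Zn]Cl)C[C@@H](C)N(C(=O)OC)[C@@H]2C | intermediate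
25 | methyl (1R,3R)-8-(benzyloxy)-6-methoxy-5-[4-methoxy-2-(2-methyl-4-oxocyclobut-2-en-1-yl)phenyl]-1,3-dimethyl-3,4-dihydro-1H-isoquinoline-2-carboxylate (mixture at the cyclobutenone CH and about the biaryl bond) | COc1cc(OCc2ccccc2)c2c(c1-c1ccc(OC)cc1C1C(C)=CC1=O)C[C@@H](C)N(C(=O)OC)[C@@H]2C | intermediate
26 | methyl (1R,3R)-8-(benzyloxy)-6-methoxy-5-{4-methoxy-2-[(1Z)-2-methyl-4-oxobuta-1,3-dien-1-yl]phenyl}-1,3-dimethyl-3,4-dihydro-1H-isoquinoline-2-carboxylate (not isolated) | COc1cc(OCc2ccccc2)c2c(c1-c1ccc(OC)cc1/C=C(C)\C=C=O)C[C@@H](C)N(C(=O)OC)[C@@H]2C | intermediate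
27 | 4a'H-naphthalen-4'-one tautomer of 28, sp3 C4a'-H, C4'=O (not isolated) | COc1cc(OCc2ccccc2)c2c(c1C1=CC=C(OC)C3C(=O)C=C(C)C=C13)C[C@@H](C)N(C(=O)OC)[C@@H]2C | intermediate
28 | methyl (1R,3R)-8-(benzyloxy)-5-(5-hydroxy-4-methoxy-7-methylnaphthalen-1-yl)-6-methoxy-1,3-dimethyl-3,4-dihydro-1H-isoquinoline-2-carboxylate (C4' naphthol) | COc1cc(OCc2ccccc2)c2c(c1-c1ccc(OC)c3c(O)cc(C)cc13)C[C@@H](C)N(C(=O)OC)[C@@H]2C | intermediate
29 | methyl (1R,3R)-8-(benzyloxy)-5-(4,5-dimethoxy-7-methylnaphthalen-1-yl)-6-methoxy-1,3-dimethyl-3,4-dihydro-1H-isoquinoline-2-carboxylate | COc1cc(OCc2ccccc2)c2c(c1-c1ccc(OC)c3c(OC)cc(C)cc13)C[C@@H](C)N(C(=O)OC)[C@@H]2C | intermediate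
30 | (1R,3R)-8-(benzyloxy)-5-(4,5-dimethoxy-7-methylnaphthalen-1-yl)-6-methoxy-1,2,3-trimethyl-1,2,3,4-tetrahydroisoquinoline | COc1cc(OCc2ccccc2)c2c(c1-c1ccc(OC)c3c(OC)cc(C)cc13)C[C@@H](C)N(C)[C@@H]2C | intermediate
31 | ancistrocongoline B, (1R,3R)-5-(4,5-dimethoxy-7-methylnaphthalen-1-yl)-6-methoxy-1,2,3-trimethyl-1,2,3,4-tetrahydroisoquinolin-8-ol | COc1cc(O)c2c(c1-c1ccc(OC)c3c(OC)cc(C)cc13)C[C@@H](C)N(C)[C@@H]2C | target

**Step count.** Total: 16 steps. Longest linear sequence: 14 steps (steps 1–9 and 12–16). Steps 10 and 11 form the two-step side branch to 22.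

**Steps most likely to fail**

Step 13. The very bulky ring C may rotate inward too slowly. The outward-rotated ketene would then be lost by dimerization or by capture of traces of water before ring D closes.
- The fallback grows ring D on a simple arene by the same cyclobutenone chemistry and makes the hindered biaryl bond afterwards. It sets out from 22 and 13 and returns at 29.
- Zinc insertion (Zn, LiCl, THF) into the C–I bond of purchased 1-bromo-2-iodo-4-methoxybenzene F1 gives (2-bromo-5-methoxyphenyl)zinc iodide F2.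
- F2 is coupled with 22 (Pd2(dba)3, P(2-furyl)3, THF) to give 4-(2-bromo-5-methoxyphenyl)-3-methylcyclobut-2-en-1-one F3.
- Thermolysis in toluene gives 5-bromo-8-methoxy-3-methylnaphthalen-1-ol F4, and methylation (MeI, K2CO3) gives 1-bromo-4,5-dimethoxy-7-methylnaphthalene F5.
- Miyaura borylation (B2pin2, Pd(dppf)Cl2, KOAc, dioxane) gives the naphthyl pinacol boronate F6.
- Suzuki–Miyaura coupling of F6 with 13 (Pd(OAc)2, SPhos, K3PO4, toluene/H2O, 100 °C) gives 29.

Step 12. Transmetalation and reductive elimination at the crowded arylzinc may be slow. Protodemetalation of 24 and decomposition of 22 on palladium could then win.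
- The fallback avoids the cross-coupling and builds the four-membered ring on the arene by a ketene cycloaddition. It sets out from 17 and returns at 25.
- Palladium-catalysed arylation of the Reformatsky reagent BrZnCH2CO2Et with 17 (Pd2(dba)3, QPhos, THF) gives the ethyl arylacetate F7, and saponification (LiOH, THF/H2O) gives the arylacetic acid F8.
- Oxalyl chloride with catalytic DMF gives the acid chloride F9. Et3N in the presence of excess ethoxyacetylene then generates the arylketene F10.
- F10 is taken up in a [2+2] cycloaddition to give the 4-aryl-3-ethoxycyclobut-2-enone F11.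
- Addition of MeLi (THF, −78 °C) to the ring carbonyl gives the tertiary carbinol F12. Dilute aqueous HCl transposes F12 to 25.

Step 9. Oxidative addition may stray into C–Br bonds of the zinc reagent or of the product, leading to oligomerization. Alternatively, the hindered C–I bond of 13 may be reduced instead of coupled.
- The fallback inverts the polarity of the partners, so that palladium inserts into the less hindered C–I bond of 14 and the crowded partner enters by transmetalation. It sets out from 13 and 14 and returns at 17.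
- Iodine–magnesium exchange of 13 (iPrMgCl·LiCl, THF, 0 °C) gives the isoquinolin-5-ylmagnesium chloride F13, and ZnCl2 gives the isoquinolin-5-ylzinc chloride F14.
- Negishi coupling of F14 with 14 (Pd(PPh3)4, THF, 50 °C) gives 17.

**Further compounds**

F1 | step 13 | 1-bromo-2-iodo-4-methoxybenzene (purchased) | COc1ccc(Br)c(I)c1
F2 | step 13 | (2-bromo-5-methoxyphenyl)zinc iodide | COc1ccc(Br)c([Zn]I)c1
F3 | step 13 | 4-(2-bromo-5-methoxyphenyl)-3-methylcyclobut-2-en-1-one | COc1ccc(Br)c(C2C(C)=CC2=O)c1
F4 | step 13 | 5-bromo-8-methoxy-3-methylnaphthalen-1-ol | COc1ccc(Br)c2cc(C)cc(O)c12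
F5 | step 13 | 1-bromo-4,5-dimethoxy-7-methylnaphthalene | COc1ccc(Br)c2cc(C)cc(OC)c12
F6 | step 13 | 2-(4,5-dimethoxy-7-methylnaphthalen-1-yl)-4,4,5,5-tetramethyl-1,3,2-dioxaborolane | COc1ccc(B2OC(C)(C)C(C)(C)O2)c2cc(C)cc(OC)c12
F7 | step 12 | ethyl arylacetate, 17 with CH2CO2Et in place of Br | COc1cc(OCc2ccccc2)c2c(c1-c1ccc(OC)cc1CC(=O)OCC)C[C@@H](C)N(C(=O)OC)[C@@H]2C
F8 | step 12 | arylacetic acid, 17 with CH2CO2H in place of Br | COc1cc(OCc2ccccc2)c2c(c1-c1ccc(OC)cc1CC(=O)O)C[C@@H](C)N(C(=O)OC)[C@@H]2C
F9 | step 12 | arylacetyl chloride, 17 with CH2COCl in place of Br | COc1cc(OCc2ccccc2)c2c(c1-c1ccc(OC)cc1CC(=O)Cl)C[C@@H](C)N(C(=O)OC)[C@@H]2C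
F10 | step 12 | arylketene, 17 with CH=C=O in place of Br | COc1cc(OCc2ccccc2)c2c(c1-c1ccc(OC)cc1C=C=O)C[C@@H](C)N(C(=O)OC)[C@@H]2C
F11 | step 12 | 4-aryl-3-ethoxycyclobut-2-enone, 17 with 2-ethoxy-4-oxocyclobut-2-en-1-yl in place of Br | COc1cc(OCc2ccccc2)c2c(c1-c1ccc(OC)cc1C1C(OCC)=CC1=O)C[C@@H](C)N(C(=O)OC)[C@@H]2C
F12 | step 12 | tertiary carbinol, 17 with 2-ethoxy-4-hydroxy-4-methylcyclobut-2-en-1-yl in place of Br | COc1cc(OCc2ccccc2)c2c(c1-c1ccc(OC)cc1C1C(OCC)=CC1(C)O)C[C@@H](C)N(C(=O)OC)[C@@H]2C
F13 | step 9 | isoquinolin-5-ylmagnesium chloride, 13 with MgCl in place of iodine | COc1cc(OCc2ccccc2)c2c(c1[Mg]Cl)C[C@@H](C)N(C(=O)OC)[C@@H]2C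
F14 | step 9 | isoquinolin-5-ylzinc chloride, 13 with ZnCl in place of iodine | COc1cc(OCc2ccccc2)c2c(c1[Zn]Cl)C[C@@H](C)N(C(=O)OC)[C@@H]2C
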